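## Structural features

The target is an unsymmetrical ether of two 2-(2-phenylethyl)chromone units. The unprimed unit is a 5,6,7,8-tetrahydrochromone: carbocyclic ring A (C4a, C5–C8, C8a) is fused through C4a=C8a to a 4-pyranone (ring C) and carries oxygen on every sp3 carbon. The primed unit is a fully aromatic chromone, benzene ring B fused to a second 4-pyranone (ring D), with a methoxy group on C7'. The halves are joined by one ether bridge from the secondary carbon C8 to the aromatic carbon C6'. The four stereocentres C5–C8 are contiguous, (5S,6R,7S,8S), with O5/O6 trans, O6/O7 trans and O7/O8 cis; C5 and C8 both sit on the pyranone double bond. Fragile points are the polyol ring (two eliminations away from an aromatic chromone once C5 is a carbonyl or an anion is formed beside it), the C5–O bond (vinylogously activated by O1), the electrophilic C2 positions of both pyranones, and vicinal silyl ethers that migrate under base. The real difficulty is the C8–O–C6' ether: C8 is a hindered carbinol between an sp2 carbon and a cis oxygen, so displacement at C8 would invert it and invite elimination, and ring B is electron-rich with no activating group for substitution at C6'. The key step uses the pattern of ring B itself: O6' is para to O1' (on C8a'), the methoxy group is on the neighbouring C7', and the only carbon substituent is on C4a', ortho to O1'. That is the 4-alkoxyphenol pattern assembled by an alkoxy(alkenyl)carbene on chromium, one CO and a terminal alkyne, so ring B can be grown on the C8 oxygen.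

## Logic of the disconnections

34 ⇒ 33. The three O–Si bonds on O5, O6 and O7 are cut last. A masked triol tolerates the organometallic and oxidative steps on the other half, and only one sensitive hydroxyl pattern is revealed at the end. The forward step must remove three hindered silyl ethers without touching the aryl alkyl ether or the pyranones.

33 ⇒ 31. The O1'–C2' bond of ring D is cut, opening the aromatic pyranone to an ortho-hydroxyaryl ynone. One ring disappears and the primed half is reduced to a substituted benzene. The forward closure must be 6-endo only, so it is relayed through an amine adduct (32).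

31 ⇒ 30 ⇒ 29. The C4' carbonyl is taken back to a silyl-protected carbinol. A conjugated ynone would not survive carbene chemistry; a propargylic silyl ether is an innocent alkyne substituent. The price is one selective desilylation and an oxidation that tolerates a free, electron-rich phenol.

29 ⇒ 23 + 28. Ring B is cut at C5'–C6', C4a'–C8a' and C8'–C8a'. The aromatic ring dissolves into a carbene carbon already bonded to O8, a two-carbon alkenyl unit carrying the methoxy group, one CO and a terminal alkyne. The hindered ether is therefore never formed by substitution at C8 or at an arene. The forward step needs regioselective alkyne insertion, reaction at the terminal and not the internal alkyne of 28, and a carbene that survives until the alkyne arrives.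

23 ⇒ 21 + 16 (through 22). The bond between the carbene carbon and O8 is cut. The hindered alcohol enters as a nucleophile at an acyl-like carbon, so the C8–O bond and its configuration are untouched and the chromium piece is separated from the chiral core. This requires that O8 is the only free hydroxyl of 16 and that the exchange runs under neutral, cold conditions.

21 ⇒ 17 + 18. The bond between the future carbene carbon and the methoxy-bearing vinyl carbon is cut: a lithiated enol ether adds to a CO ligand. Both partners are bulk chemicals.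

28 ⇒ 27 ⇒ 26 ⇒ 24. The O–Si bond, the bond from the carbinol carbon to the ethynyl group, and the bond from the formyl carbon to the alkyne are cut in turn. Each forward step is an acetylide or Grignard addition, and the racemic carbinol is acceptable because it is oxidised later.

16 ⇒ 15 ⇒ 14. These are protecting-group operations: O8 carries a silyl group different from those on O5–O7, so it can be freed alone. The forward steps need clean kinetic differentiation of silyl ethers and no basic conditions once O8–H sits beside a cis silyl ether.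

14 ⇒ 13. The C5–H bond is cut, returning C5 to a ketone. The C5 carbonyl is what makes C4a nucleophilic for the annulation below. The forward reduction must set C5 trans to O6, which is secured by hydride delivery from the free O6 hydroxyl.

13 ⇒ 6 + 9 (through 10–12). Ring C is cut at C4–C4a and O1–C8a. The bicycle falls apart into a cyclohexenone bearing nitrogen on C8a and a five-carbon acylketene source. Nitrogen fixes which carbon receives O1. O6 must be masked while the ketene is present.

9 ⇒ 7 (through 8). The side-chain C–C bond next to the phenyl-bearing carbon is cut; the forward step is a vinylogous enolate benzylation.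

6 ⇒ 5 ⇒ 4 ⇒ 3 ⇒ 2 ⇒ 1. The C8a–N bond goes back to C8a–Br, the C5 carbonyl to an allylic alcohol, and the C5–O and C6–O bonds to the unhalogenated alkene of the diene. The two silyl groups go back to the cis-diol. The forward steps need silylation of the hydroxyl remote from bromine first, dihydroxylation anti to the silyloxy groups, and oxidation of the allylic hydroxyl only.

## Other disconnections considered

Alternative 1: The cut runs through ring C at C4–C4a and O1–C8a. In the forward sense acylketene 11, released thermally from 9, would acylate C4a of the cis-diol-derived pyrrolidine enaminone A2; the enol oxygen would then displace the amine at C8a to give the 5-oxo-tetrahydrochromone A1 (7,8-acetonide, 6-silyl ether). In its favour: neutral conditions, regiochemistry dictated by nitrogen, a short path from 1, and an acetonide sturdier than the mixed silyl pattern used here. Against it as the strategic step: the ether C8–O–C6' remains unmade. After reduction at C5 and acetonide removal, O7 and O8 would have to be told apart, and a ready-made phenol such as A3 would have to be joined to a hindered, elimination-prone secondary carbon. Substitution there would invert C8, and cross-coupling would need base beside a silyl ether. Comparison: on the bonds of ring C the two plans are equal, since the same annulation is step 7 of the chosen route. On step economy up to the bicyclic core alternative 1 is the better, because A1 needs fewer protecting-group operations than 16. On structure it offers no solution for ring B and the ether, which the chosen plan solves without touching the C8–O bond. On mechanism both rest on thermal pericyclic chemistry, and that of alternative 1 is the better precedented.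

Alternative 2: The cut removes C2–C3 and C2'–C3' and then O1–C2 and O1'–C2', so both pyranones are made at once. In the forward sense multiple deprotonation of the bis(acetyl) ether A5 and two Claisen acylations by the ester A6, followed by acid-mediated cyclodehydration, would give the tri-O-benzyl ether A4. In its favour: both side chains and both pyranones arise in one operation from a cheap ester, and on the aromatic half this is the classical, robust chromone synthesis. Against it here: the aliphatic half of A5 is a 2-acetylcyclohexanone enol with a benzyloxy group β to the carbonyl system and an aryloxy group α to it. Excess strong base (phenol, enol and two methyl ketones must all be deprotonated) and the later acid treatment both invite β-elimination and aromatisation of ring A. A5 also already contains the hindered ether, so that problem is only moved to an earlier, equally unactivated stage. The final debenzylation must spare two pyranone double bonds. Comparison: in step economy after the ether is in place alternative 2 is the better, and for ring D its chemistry is at least the equal of the ynone closure used here. On structure and mechanism the chosen plan is safer for ring A, because ring C is closed under neutral conditions while C5 is still a ketone, and it is the only one of the two that answers how the ether is made.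

Alternative 3: The cut is through ring A at C4a–C8a, together with the C4–O bond of a temporary isoxazole. In the forward sense a chain derived from D-glucose A9 would be elaborated to the aldoxime A8, which carries the aryl ether and a tethered alkyne. Oxidative activation of A8 would trigger an intramolecular [3+2] cycloaddition of the resulting dipole to the alkyne, closing the six-membered carbocycle and the fused isoxazole of A7. In its favour: all four stereocentres come from the chiral pool with no reduction step, the ring closure is intramolecular and regiospecific, and the aryl ether can be formed by substitution on an open-chain carbinol where either configuration is accessible. Against it here: the sequence is long, the complete chromone of the primed half must be carried through sugar chemistry, and the isoxazole still has to be opened reductively in the presence of benzyl ethers and pyranones. The side-chain carbinol must then be oxidised and ring C closed with loss of nitrogen, and three benzyl ethers must be removed at the end. Comparison: on stereochemical security alternative 3 is the better of the two, since the chosen plan must set C5 by a directed reduction. On mechanism the two key steps are equally reliable pericyclic processes. On step economy and on the number of late redox and unmasking operations the chosen plan is clearly shorter.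

Key step: step 16

Remark: TBS = tert-butyldimethylsilyl, TES = triethylsilyl, TMS = trimethylsilyl (TBSO and so on for the ethers); unprimed locants refer to the tetrahydrochromone, primed ones to the aromatic chromone.
Remark: 27–30 are carried as pairs of epimers at the side-chain carbinol carbon, which becomes the C4' carbonyl in step 18; carbonyl ligands on chromium are written Cr=C=O in the SMILES strings.

## Steps

Step 1
Reactants: 1 (1S,2S)-3-bromocyclohexa-3,5-diene-1,2-diol
Product: 2 (1S,6S)-2-bromo-6-(TBSO)cyclohexa-2,4-dien-1-ol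
Conditions: TBSCl (1.05 equiv), imidazole, DMF, −10 °C
Reagents that add atoms: tert-butyldimethylsilyl chloride, CC(C)(C)[Si](C)(C)Cl
Why: Kinetic monosilylation (silyl ether formation): the hydroxyl remote from bromine is the less hindered one, the other being flanked by the brominated sp2 carbon, so one equivalent of the bulky chlorosilane in the cold should silylate it selectively; no stereocentre is touched.

Step 2
Reactants: 2 mono-TBS dienol
Product: 3 (5S,6S)-1-bromo-5-(TBSO)-6-(TESO)cyclohexa-1,3-diene
Conditions: TESCl, imidazole, DMF, 0 °C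
Reagents that add atoms: triethylsilyl chloride, CC[Si](Cl)(CC)CC
Why: Silyl ether formation on the remaining allylic hydroxyl; imidazole conditions generate no free alkoxide, so no silyl migration is expected, and the triethylsilyl group labels the future O8 for later selective removal.

Step 3
Reactants: 3 bis-silyl bromodiene
Product: 4 (1R,2R,5S,6S)-4-bromo-6-(TBSO)-5-(TESO)cyclohex-3-ene-1,2-diol
Conditions: OsO4 (cat.), NMO, acetone–H2O, 0 °C → rt
Reagents that add atoms: N-methylmorpholine N-oxide, C[N+]1([O-])CCOCC1; water, O
Why: Upjohn dihydroxylation: OsO4 adds suprafacially to the more electron-rich, unhalogenated alkene from the face opposite the two silyloxy groups, which places the future O6 (and, transiently, O5) anti to O7.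

Step 4
Reactants: 4 ene-diol
Product: 5 (4S,5S,6S)-3-bromo-5-(TBSO)-6-hydroxy-4-(TESO)cyclohex-2-en-1-one
Conditions: MnO2 (activated, excess), CH2Cl2, rt
Reagents that add atoms: none
Why: Chemoselective MnO2 oxidation of the allylic hydroxyl beside a non-allylic one under neutral conditions should give the β-bromo enone; the carbinol centre that becomes C6 is untouched.

Step 5
Reactants: 5 hydroxy β-bromo enone
Product: 6 (4R,5S,6S)-5-(TBSO)-6-hydroxy-3-(pyrrolidin-1-yl)-4-(TESO)cyclohex-2-en-1-one
Conditions: pyrrolidine (2.5 equiv), CH2Cl2, 0 °C → rt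
Reagents that add atoms: pyrrolidine, C1CCNC1
Why: Addition–elimination (vinylogous acyl substitution) of the secondary amine at the β-carbon of the bromo enone gives the vinylogous amide, with the extra amine taking up HBr; nitrogen now marks the carbon that will receive O1.

Step 6
Reactants: 7 2,2,6-trimethyl-4H-1,3-dioxin-4-one
Product: 9 2,2-dimethyl-6-(2-phenylethyl)-4H-1,3-dioxin-4-one, via lithium dienolate 8 (not isolated)
Conditions: LiN(i-Pr)2, THF, −78 °C; BnBr, DMPU, −78 → −20 °C
Reagents that add atoms: benzyl bromide, BrCc1ccccc1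
Why: γ-Alkylation of the extended enolate of the dioxinone with a reactive benzylic halide (vinylogous enolate alkylation) installs the 2-phenylethyl chain.

Step 7
Reactants: 6 hydroxy enaminone; 9 phenylethyl dioxinone
Product: 13 (6S,7S,8S)-7-(TBSO)-6-hydroxy-2-(2-phenylethyl)-8-(TESO)-7,8-dihydro-4H-chromene-4,5(6H)-dione, via O6-TMS enaminone 10 (not isolated), via acylketene 11 (not isolated), via O6-TMS pyranone 12 (not isolated)
Conditions: BSA, CH2Cl2, rt, then evaporate; 9 (3 equiv), PhMe, 110 °C; then citric acid, MeOH, 0 °C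
Reagents that add atoms: none
Why: Transient O-silylation keeps O6 from being acylated; thermal retro-[4+2] of 9 releases acylketene 11, which is attacked by the nucleophilic α-carbon of the enaminone (C4–C4a), after which the enol oxygen adds to the amine-bearing carbon and pyrrolidine is expelled (O1–C8a), closing the 4-pyranone (acylketene–enaminone annulation). Mild acid methanolysis then removes only the TMS group.

Step 8
Reactants: 13 6-hydroxy-5-oxo-tetrahydrochromone
Product: 14 (5S,6R,7S,8S)-7-(TBSO)-5,6-dihydroxy-2-(2-phenylethyl)-8-(TESO)-5,6,7,8-tetrahydro-4H-chromen-4-one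
Conditions: Me4NBH(OAc)3, MeCN–AcOH, −30 → 0 °C
Reagents that add atoms: none
Why: Hydroxyl-directed triacetoxyborohydride reduction (Evans–Saksena type): the C6 hydroxyl binds boron and delivers hydride to the same face of the C5 carbonyl, so H5 enters cis to O6 and the new hydroxyl is trans to O6 (5S); the reagent is too mild to attack the pyranone.

Step 9
Reactants: 14 trans-5,6-diol
Product: 15 (5S,6R,7S,8S)-5,6,7-tris(TBSO)-2-(2-phenylethyl)-8-(TESO)-5,6,7,8-tetrahydro-4H-chromen-4-one
Conditions: TBSOTf, 2,6-lutidine, CH2Cl2, −78 → 0 °C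
Reagents that add atoms: tert-butyldimethylsilyl trifluoromethanesulfonate, CC(C)(C)[Si](C)(C)OS(=O)(=O)C(F)(F)F
Why: Silyl triflate with a hindered pyridine base silylates both secondary hydroxyls (silyl ether formation) without alkoxide formation, so no silyl group should move.

Step 10
Reactants: 15 tetrasilyl ether
Product: 16 (5S,6R,7R,8S)-5,6,7-tris(TBSO)-8-hydroxy-2-(2-phenylethyl)-5,6,7,8-tetrahydro-4H-chromen-4-one
Conditions: HF·pyridine, pyridine, THF, 0 °C
Reagents that add atoms: none
Why: Kinetic differentiation of silyl ethers: buffered HF·pyridine cleaves the triethylsilyl ether much faster than the three TBS ethers, and the acidic medium excludes O7→O8 silyl migration, so only the C8 hydroxyl is freed.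

Step 11
Reactants: 17 methyl vinyl ether; 18 chromium hexacarbonyl
Product: 21 tetramethylammonium pentacarbonyl(2-methoxy-1-oxidoprop-2-en-1-ylidene)chromate, via 1-methoxyvinyllithium 19 (not isolated), via lithium acylchromate 20 (not isolated)
Conditions: t-BuLi, THF, −78 → 0 °C; Cr(CO)6, −78 °C → rt; Me4NBr, H2O
Reagents that add atoms: tetramethylammonium bromide, C[N+](C)(C)C.[Br-]
Why: α-Lithiation of the enol ether gives an acyl-anion-type vinyllithium that adds to a CO ligand of Cr(CO)6 (acylmetalate stage of the Fischer carbene synthesis); cation exchange gives a handleable ammonium acylate.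

Step 12
Reactants: 21 ammonium acylchromate; 16 C8 alcohol
Product: 23 pentacarbonyl[(1-methoxyvinyl){[(5S,6R,7R,8S)-5,6,7-tris(TBSO)-4-oxo-2-(2-phenylethyl)-5,6,7,8-tetrahydro-4H-chromen-8-yl]oxy}carbene]chromium, via acetoxycarbene 22 (not isolated)
Conditions: AcBr, CH2Cl2, −40 °C; then 16, −40 → −10 °C
Reagents that add atoms: none
Why: O-Acylation of the acylate gives a highly electrophilic acyloxycarbene, at whose carbene carbon the hindered alcohol displaces acetate by addition–elimination (alkoxy exchange of acyloxycarbenes); the C8–O bond is not involved, so C8 keeps its configuration.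

Step 13
Reactants: 24 4-phenylbut-1-yne
Product: 26 5-phenylpent-2-ynal, via lithium acetylide 25 (not isolated)
Conditions: n-BuLi, THF, −78 °C; DMF; aq. KH2PO4
Reagents that add atoms: N,N-dimethylformamide, CN(C)C=O
Why: Formylation of the lithium acetylide with DMF and buffered hydrolysis of the hemiaminal gives the ynal (acetylide formylation).

Step 14
Reactants: 26 5-phenylpent-2-ynal
Product: 27 7-phenylhepta-1,4-diyn-3-ol (racemic)
Conditions: HC≡CMgBr, THF, −78 → 0 °C; aq. NH4Cl
Reagents that add atoms: ethynylmagnesium bromide, C#C[Mg]Br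
Why: Grignard 1,2-addition to the ynal gives the bis-propargylic alcohol; the racemate is acceptable because this carbon becomes the C4' carbonyl.

Step 15
Reactants: 27 diynol
Product: 28 7-phenyl-3-(TESO)hepta-1,4-diyne (racemic)
Conditions: TESCl, imidazole, CH2Cl2, 0 °C
Reagents that add atoms: triethylsilyl chloride, CC[Si](Cl)(CC)CC
Why: Silyl ether formation; the triethylsilyl group masks the carbinol during the benzannulation and can later be removed beside TBS ethers.

Step 16
Reactants: 23 alkoxy(1-methoxyvinyl)carbene complex; 28 silyloxy diyne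
Product: 29 (5S,6R,7R,8S)-5,6,7-tris(TBSO)-8-{4-hydroxy-2-methoxy-5-[5-phenyl-1-(TESO)pent-2-yn-1-yl]phenoxy}-2-(2-phenylethyl)-5,6,7,8-tetrahydro-4H-chromen-4-one (two side-chain epimers)
Conditions: 28 (2 equiv), THF, 55 °C, Ar; then air, rt
Reagents that add atoms: none
Why: Thermal loss of one CO from the zerovalent chromium carbene opens a site for the terminal alkyne of 28, which inserts into the Cr=C bond with its unsubstituted carbon bonded to the former carbene carbon (C5'–C6'). CO insertion into the resulting vinylcarbene gives a chromium-bound dienylketene (C4a'–C8a'), which closes onto the CH2 terminus of the methoxyvinyl unit (C8'–C8a') and tautomerises to the 4-alkoxyphenol. The closest known reaction type is the Dötz benzannulation of alkoxy(alkenyl)carbene chromium complexes, including α-alkoxyalkenyl carbenes and carbenes with chiral secondary alkoxy groups, with terminal alkynes. Ring B is closed as a six-membered ring by 6π-electrocyclisation of the metal-templated dienylketene, a formal [3+2+1] assembly. No stereocentre is created: C5–C8 are spectators and the epimeric side-chain carbon brought in by racemic 28 is erased in step 18. The step needs regioselective insertion, which the steric difference between hydrogen and the branched propargylic substituent of a terminal alkyne should secure by placing the large group ortho to the new phenol. It also needs reaction at the terminal and not the internal alkyne, favoured by the much faster coordination of terminal alkynes, and phenol formation over CO-free cyclisation, favoured by chromium, an alkenyl carbene and an ether solvent. Exposure to air releases any chromium tricarbonyl still bound to the new arene.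

Step 17
Reactants: 29 benzannulation product
Product: 30 (5S,6R,7R,8S)-5,6,7-tris(TBSO)-8-[4-hydroxy-5-(1-hydroxy-5-phenylpent-2-yn-1-yl)-2-methoxyphenoxy]-2-(2-phenylethyl)-5,6,7,8-tetrahydro-4H-chromen-4-one (two side-chain epimers)
Conditions: HF·pyridine, pyridine, THF, 0 °C
Reagents that add atoms: none
Why: Selective fluoride cleavage of the secondary triethylsilyl ether beside three TBS ethers (kinetic differentiation by substitution at silicon); buffering avoids ionisation of the benzylic, propargylic carbinol.

Step 18
Reactants: 30 phenol carbinol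
Product: 31 (5S,6R,7R,8S)-5,6,7-tris(TBSO)-8-[4-hydroxy-2-methoxy-5-(5-phenylpent-2-ynoyl)phenoxy]-2-(2-phenylethyl)-5,6,7,8-tetrahydro-4H-chromen-4-one
Conditions: MnO2 (activated), CH2Cl2, rt
Reagents that add atoms: none
Why: MnO2 oxidation of a doubly activated (benzylic and propargylic) alcohol to the ynone runs under neutral heterogeneous conditions that should tolerate the phenol; it also removes the epimeric centre.

Step 19
Reactants: 31 ortho-hydroxyaryl ynone
Product: 33 (5S,6R,7R,8S)-5,6,7-tris(TBSO)-8-{[7-methoxy-4-oxo-2-(2-phenylethyl)-4H-chromen-6-yl]oxy}-2-(2-phenylethyl)-5,6,7,8-tetrahydro-4H-chromen-4-one, via diethylamino enone 32 (not isolated)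
Conditions: Et2NH, EtOH, rt
Reagents that add atoms: none
Why: Amine-relayed chromone synthesis from an ortho-hydroxyaryl ynone: conjugate addition of the amine gives enaminone 32, and the phenol oxygen then attacks the same β-carbon with loss of the amine (addition–elimination), so ring D closes only in the 6-endo sense.

Step 20
Reactants: 33 tris-TBS ether
Product: 34 (5S,6R,7S,8S)-5,6,7-trihydroxy-8-{[7-methoxy-4-oxo-2-(2-phenylethyl)-4H-chromen-6-yl]oxy}-2-(2-phenylethyl)-5,6,7,8-tetrahydro-4H-chromen-4-one
Conditions: HF·pyridine, THF, 0 °C → rt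
Reagents that add atoms: none
Why: Global fluoride desilylation of three secondary silyl ethers under mildly acidic conditions should leave the aryl alkyl ether, both pyranones and all four stereocentres untouched.

## Compound list

1 | (1S,2S)-3-bromocyclohexa-3,5-diene-1,2-diol | O[C@@H]1C(Br)=CC=C[C@@H]1O | starting material
2 | (1S,6S)-2-bromo-6-(TBSO)cyclohexa-2,4-dien-1-ol | O[C@@H]1C(Br)=CC=C[C@@H]1O[Si](C)(C)C(C)(C)C | intermediate
3 | (5S,6S)-1-bromo-5-(TBSO)-6-(TESO)cyclohexa-1,3-diene | CC[Si](CC)(CC)O[C@@H]1C(Br)=CC=C[C@@H]1O[Si](C)(C)C(C)(C)C | intermediate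
4 | (1R,2R,5S,6S)-4-bromo-6-(TBSO)-5-(TESO)cyclohex-3-ene-1,2-diol | CC[Si](CC)(CC)O[C@@H]1C(Br)=C[C@@H](O)[C@@H](O)[C@@H]1O[Si](C)(C)C(C)(C)C | intermediate
5 | (4S,5S,6S)-3-bromo-5-(TBSO)-6-hydroxy-4-(TESO)cyclohex-2-en-1-one | CC[Si](CC)(CC)O[C@@H]1C(Br)=CC(=O)[C@@H](O)[C@@H]1O[Si](C)(C)C(C)(C)C | intermediate
6 | (4R,5S,6S)-5-(TBSO)-6-hydroxy-3-(pyrrolidin-1-yl)-4-(TESO)cyclohex-2-en-1-one | CC[Si](CC)(CC)O[C@@H]1C(N2CCCC2)=CC(=O)[C@@H](O)[C@@H]1O[Si](C)(C)C(C)(C)C | intermediate
7 | 2,2,6-trimethyl-4H-1,3-dioxin-4-one | CC1=CC(=O)OC(C)(C)O1 | starting material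
8 | lithium 2,2-dimethyl-6-methylidene-6H-1,3-dioxin-4-olate | [Li+].C=C1C=C([O-])OC(C)(C)O1 | intermediate (not isolated)
9 | 2,2-dimethyl-6-(2-phenylethyl)-4H-1,3-dioxin-4-one | CC1(C)OC(CCc2ccccc2)=CC(=O)O1 | intermediate
10 | (4R,5R,6S)-5-(TBSO)-3-(pyrrolidin-1-yl)-4-(TESO)-6-(TMSO)cyclohex-2-en-1-one | CC[Si](CC)(CC)O[C@@H]1C(N2CCCC2)=CC(=O)[C@@H](O[Si](C)(C)C)[C@@H]1O[Si](C)(C)C(C)(C)C | intermediate (not isolated)
11 | 3-oxo-5-phenylpent-1-en-1-one (acylketene) | O=C=CC(=O)CCc1ccccc1 | intermediate (not isolated)
12 | (6S,7R,8S)-7-(TBSO)-2-(2-phenylethyl)-8-(TESO)-6-(TMSO)-7,8-dihydro-4H-chromene-4,5(6H)-dione | CC[Si](CC)(CC)O[C@@H]1c2oc(CCc3ccccc3)cc(=O)c2C(=O)[C@@H](O[Si](C)(C)C)[C@@H]1O[Si](C)(C)C(C)(C)C | intermediate (not isolated)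
13 | (6S,7S,8S)-7-(TBSO)-6-hydroxy-2-(2-phenylethyl)-8-(TESO)-7,8-dihydro-4H-chromene-4,5(6H)-dione | CC[Si](CC)(CC)O[C@@H]1c2oc(CCc3ccccc3)cc(=O)c2C(=O)[C@@H](O)[C@@H]1O[Si](C)(C)C(C)(C)C | intermediate
14 | (5S,6R,7S,8S)-7-(TBSO)-5,6-dihydroxy-2-(2-phenylethyl)-8-(TESO)-5,6,7,8-tetrahydro-4H-chromen-4-one | CC[Si](CC)(CC)O[C@@H]1c2oc(CCc3ccccc3)cc(=O)c2[C@H](O)[C@@H](O)[C@@H]1O[Si](C)(C)C(C)(C)C | intermediate
15 | (5S,6R,7S,8S)-5,6,7-tris(TBSO)-2-(2-phenylethyl)-8-(TESO)-5,6,7,8-tetrahydro-4H-chromen-4-one | CC[Si](CC)(CC)O[C@@H]1c2oc(CCc3ccccc3)cc(=O)c2[C@H](O[Si](C)(C)C(C)(C)C)[C@@H](O[Si](C)(C)C(C)(C)C)[C@@H]1O[Si](C)(C)C(C)(C)C | intermediate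
16 | (5S,6R,7R,8S)-5,6,7-tris(TBSO)-8-hydroxy-2-(2-phenylethyl)-5,6,7,8-tetrahydro-4H-chromen-4-one | O[C@@H]1c2oc(CCc3ccccc3)cc(=O)c2[C@H](O[Si](C)(C)C(C)(C)C)[C@@H](O[Si](C)(C)C(C)(C)C)[C@@H]1O[Si](C)(C)C(C)(C)C | intermediate
17 | methyl vinyl ether | C=COC | starting material
18 | chromium hexacarbonyl | O=C=[Cr](=C=O)(=C=O)(=C=O)(=C=O)=C=O | starting material
19 | 1-methoxyvinyllithium | [Li]C(=C)OC | intermediate (not isolated)
20 | lithium pentacarbonyl(2-methoxy-1-oxidoprop-2-en-1-ylidene)chromate | [Li+].C=C(OC)C([O-])=[Cr](=C=O)(=C=O)(=C=O)(=C=O)=C=O | intermediate (not isolated)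
21 | tetramethylammonium pentacarbonyl(2-methoxy-1-oxidoprop-2-en-1-ylidene)chromate | C[N+](C)(C)C.C=C(OC)C([O-])=[Cr](=C=O)(=C=O)(=C=O)(=C=O)=C=O | intermediate
22 | pentacarbonyl[acetoxy(1-methoxyvinyl)carbene]chromium | C=C(OC)C(OC(C)=O)=[Cr](=C=O)(=C=O)(=C=O)(=C=O)=C=O | intermediate (not isolated)
23 | pentacarbonyl[(1-methoxyvinyl){[(5S,6R,7R,8S)-5,6,7-tris(TBSO)-4-oxo-2-(2-phenylethyl)-5,6,7,8-tetrahydro-4H-chromen-8-yl]oxy}carbene]chromium | C=C(OC)C(O[C@@H]1c2oc(CCc3ccccc3)cc(=O)c2[C@H](O[Si](C)(C)C(C)(C)C)[C@@H](O[Si](C)(C)C(C)(C)C)[C@@H]1O[Si](C)(C)C(C)(C)C)=[Cr](=C=O)(=C=O)(=C=O)(=C=O)=C=O | intermediate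
24 | 4-phenylbut-1-yne | C#CCCc1ccccc1 | starting material
25 | (4-phenylbut-1-yn-1-yl)lithium | [Li]C#CCCc1ccccc1 | intermediate (not isolated)
26 | 5-phenylpent-2-ynal | O=CC#CCCc1ccccc1 | intermediate
27 | 7-phenylhepta-1,4-diyn-3-ol (racemic) | C#CC(O)C#CCCc1ccccc1 | intermediate
28 | 7-phenyl-3-(TESO)hepta-1,4-diyne (racemic) | C#CC(O[Si](CC)(CC)CC)C#CCCc1ccccc1 | intermediate
29 | (5S,6R,7R,8S)-5,6,7-tris(TBSO)-8-{4-hydroxy-2-methoxy-5-[5-phenyl-1-(TESO)pent-2-yn-1-yl]phenoxy}-2-(2-phenylethyl)-5,6,7,8-tetrahydro-4H-chromen-4-one (two side-chain epimers) | COc1cc(O)c(C(O[Si](CC)(CC)CC)C#CCCc2ccccc2)cc1O[C@@H]1c2oc(CCc3ccccc3)cc(=O)c2[C@H](O[Si](C)(C)C(C)(C)C)[C@@H](O[Si](C)(C)C(C)(C)C)[C@@H]1O[Si](C)(C)C(C)(C)C | intermediate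
30 | (5S,6R,7R,8S)-5,6,7-tris(TBSO)-8-[4-hydroxy-5-(1-hydroxy-5-phenylpent-2-yn-1-yl)-2-methoxyphenoxy]-2-(2-phenylethyl)-5,6,7,8-tetrahydro-4H-chromen-4-one (two side-chain epimers) | COc1cc(O)c(C(O)C#CCCc2ccccc2)cc1O[C@@H]1c2oc(CCc3ccccc3)cc(=O)c2[C@H](O[Si](C)(C)C(C)(C)C)[C@@H](O[Si](C)(C)C(C)(C)C)[C@@H]1O[Si](C)(C)C(C)(C)C | intermediate
31 | (5S,6R,7R,8S)-5,6,7-tris(TBSO)-8-[4-hydroxy-2-methoxy-5-(5-phenylpent-2-ynoyl)phenoxy]-2-(2-phenylethyl)-5,6,7,8-tetrahydro-4H-chromen-4-one | COc1cc(O)c(C(=O)C#CCCc2ccccc2)cc1O[C@@H]1c2oc(CCc3ccccc3)cc(=O)c2[C@H](O[Si](C)(C)C(C)(C)C)[C@@H](O[Si](C)(C)C(C)(C)C)[C@@H]1O[Si](C)(C)C(C)(C)C | intermediate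
32 | (5S,6R,7R,8S)-5,6,7-tris(TBSO)-8-{5-[3-(diethylamino)-5-phenylpent-2-enoyl]-4-hydroxy-2-methoxyphenoxy}-2-(2-phenylethyl)-5,6,7,8-tetrahydro-4H-chromen-4-one | COc1cc(O)c(C(=O)C=C(CCc2ccccc2)N(CC)CC)cc1O[C@@H]1c2oc(CCc3ccccc3)cc(=O)c2[C@H](O[Si](C)(C)C(C)(C)C)[C@@H](O[Si](C)(C)C(C)(C)C)[C@@H]1O[Si](C)(C)C(C)(C)C | intermediate (not isolated)
33 | (5S,6R,7R,8S)-5,6,7-tris(TBSO)-8-{[7-methoxy-4-oxo-2-(2-phenylethyl)-4H-chromen-6-yl]oxy}-2-(2-phenylethyl)-5,6,7,8-tetrahydro-4H-chromen-4-one | COc1cc2oc(CCc3ccccc3)cc(=O)c2cc1O[C@@H]1c2oc(CCc3ccccc3)cc(=O)c2[C@H](O[Si](C)(C)C(C)(C)C)[C@@H](O[Si](C)(C)C(C)(C)C)[C@@H]1O[Si](C)(C)C(C)(C)C | intermediate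
34 | (5S,6R,7S,8S)-5,6,7-trihydroxy-8-{[7-methoxy-4-oxo-2-(2-phenylethyl)-4H-chromen-6-yl]oxy}-2-(2-phenylethyl)-5,6,7,8-tetrahydro-4H-chromen-4-one | COc1cc2oc(CCc3ccccc3)cc(=O)c2cc1O[C@@H]1c2oc(CCc3ccccc3)cc(=O)c2[C@H](O)[C@@H](O)[C@@H]1O | target

## Step count and least certain steps

Total: 20 steps. Longest linear sequence: 15 steps (steps 1–5, 7–10, 12, 16–20).

Step 16 (key step). Most likely to go wrong: the electron-rich, hindered carbene may decompose thermally or follow CO-free cyclisation paths before the phenol forms, and the skipped diyne may ionise at its propargylic silyl ether or bind chromium through its internal alkyne. Fallback, setting out from 23 and returning at 30: benzannulation of 23 with commercial 3,3-diethoxyprop-1-yne under the same conditions would give the salicylaldehyde diethyl acetal F1. Mild acid hydrolysis (pyridinium tosylate, acetone–water) would free the ortho-hydroxybenzaldehyde F2. Addition of excess lithium acetylide 25 at −78 °C would then give 30, so the C2'–C3' unit is added after ring B exists rather than carried through the benzannulation. If the failure lies in the carbene itself, the fallback of step 12 applies.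

Step 12. Most likely to go wrong: attack of the hindered C8 hydroxyl may be so slow that the thermolabile acetoxycarbene decomposes first, or the alcohol may add to the vinyl terminus instead of the carbene carbon. Fallback, setting out from 16 and returning at 33: ring B is brought in ready-made. Commercial 1-(5-bromo-2-hydroxy-4-methoxyphenyl)ethanone F3 is condensed with methyl 3-phenylpropanoate (NaH, THF) to the 1,3-diketone F4, which acid cyclises to 6-bromo-7-methoxy-2-(2-phenylethyl)chromone F5. Palladium-catalysed etherification of 16 with F5 ([Pd(allyl)Cl]2, a bulky biarylphosphine such as RockPhos, Cs2CO3, toluene, 90 °C) would then give 33. The weakness of this route is base beside the O7 silyl ether.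

Step 7. Most likely to go wrong: the TMS group may be lost before or during ketene generation, leading to acylation of O6, or the polyoxygenated enaminone may undergo thermal β-elimination toward an aromatic ring. Fallback, setting out from 6 and returning at 15: silylation with TBSOTf and 2,6-lutidine gives the robust 6-O-TBS enaminone F6, annulation with 9 in toluene at 110 °C gives the 6-O-TBS 5-oxo-tetrahydrochromone F7, Luche reduction (NaBH4, CeCl3·7H2O, MeOH, −78 °C) gives the C5 alcohol F8, and silylation with TBSOTf gives 15. The cost is that C5 is then set by substrate control (axial hydride attack) instead of directed delivery.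

Step 4. Most likely to go wrong: oxidative cleavage of the cis-glycol or further oxidation of the α-ketol may compete with an allylic oxidation slowed by the electron-poor bromoalkene. Fallback, setting out from 3 and returning at 5: epoxidation with mCPBA (NaHCO3, CH2Cl2, 0 °C) on the face away from the silyloxy groups gives the vinyl epoxide F9. Brief hydrolytic anti opening at the allylic carbon (dilute HClO4, THF–H2O, 0 °C) gives the trans-diol F10, which lacks the cis-glycol geometry prone to cleavage. MnO2 oxidation of its allylic hydroxyl then gives 5 with the same C6 configuration.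

Step 18. Most likely to go wrong: the electron-rich 4-alkoxyphenol may be oxidised (phenoxy radical coupling or quinone formation) in competition with the carbinol. Fallback, setting out from 30 and returning at 31: the phenol is silylated selectively (TBSCl, imidazole, CH2Cl2, 0 °C) to the aryl silyl ether F11, the carbinol is oxidised with MnO2 to the O-silylated ynone F12, and the phenolic silyl group alone is removed with KHF2 in MeOH to give 31.

## Further compounds

F1 | step 16 | (5S,6R,7R,8S)-5,6,7-tris(TBSO)-8-[5-(diethoxymethyl)-4-hydroxy-2-methoxyphenoxy]-2-(2-phenylethyl)-5,6,7,8-tetrahydro-4H-chromen-4-one | COc1cc(O)c(C(OCC)OCC)cc1O[C@@H]1c2oc(CCc3ccccc3)cc(=O)c2[C@H](O[Si](C)(C)C(C)(C)C)[C@@H](O[Si](C)(C)C(C)(C)C)[C@@H]1O[Si](C)(C)C(C)(C)C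
F2 | step 16 | (5S,6R,7R,8S)-5,6,7-tris(TBSO)-8-(5-formyl-4-hydroxy-2-methoxyphenoxy)-2-(2-phenylethyl)-5,6,7,8-tetrahydro-4H-chromen-4-one | COc1cc(O)c(C=O)cc1O[C@@H]1c2oc(CCc3ccccc3)cc(=O)c2[C@H](O[Si](C)(C)C(C)(C)C)[C@@H](O[Si](C)(C)C(C)(C)C)[C@@H]1O[Si](C)(C)C(C)(C)C
F3 | step 12 | 1-(5-bromo-2-hydroxy-4-methoxyphenyl)ethanone | COc1cc(O)c(C(C)=O)cc1Br
F4 | step 12 | 1-(5-bromo-2-hydroxy-4-methoxyphenyl)-5-phenylpentane-1,3-dione | COc1cc(O)c(C(=O)CC(=O)CCc2ccccc2)cc1Br
F5 | step 12 | 6-bromo-7-methoxy-2-(2-phenylethyl)-4H-chromen-4-one | COc1cc2oc(CCc3ccccc3)cc(=O)c2cc1Br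
F6 | step 7 | (4R,5R,6S)-5,6-bis(TBSO)-3-(pyrrolidin-1-yl)-4-(TESO)cyclohex-2-en-1-one | CC[Si](CC)(CC)O[C@@H]1C(N2CCCC2)=CC(=O)[C@@H](O[Si](C)(C)C(C)(C)C)[C@@H]1O[Si](C)(C)C(C)(C)C
F7 | step 7 | (6S,7R,8S)-6,7-bis(TBSO)-2-(2-phenylethyl)-8-(TESO)-7,8-dihydro-4H-chromene-4,5(6H)-dione | CC[Si](CC)(CC)O[C@@H]1c2oc(CCc3ccccc3)cc(=O)c2C(=O)[C@@H](O[Si](C)(C)C(C)(C)C)[C@@H]1O[Si](C)(C)C(C)(C)C
F8 | step 7 | (5S,6R,7S,8S)-6,7-bis(TBSO)-5-hydroxy-2-(2-phenylethyl)-8-(TESO)-5,6,7,8-tetrahydro-4H-chromen-4-one | CC[Si](CC)(CC)O[C@@H]1c2oc(CCc3ccccc3)cc(=O)c2[C@H](O)[C@@H](O[Si](C)(C)C(C)(C)C)[C@@H]1O[Si](C)(C)C(C)(C)C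
F9 | step 4 | (1R,4S,5S,6R)-3-bromo-5-(TBSO)-4-(TESO)-7-oxabicyclo[4.1.0]hept-2-ene | CC[Si](CC)(CC)O[C@@H]1C(Br)=C[C@H]2O[C@H]2[C@@H]1O[Si](C)(C)C(C)(C)C
F10 | step 4 | (1R,2S,5S,6S)-4-bromo-6-(TBSO)-5-(TESO)cyclohex-3-ene-1,2-diol | CC[Si](CC)(CC)O[C@@H]1C(Br)=C[C@H](O)[C@@H](O)[C@@H]1O[Si](C)(C)C(C)(C)C
F11 | step 18 | (5S,6R,7R,8S)-5,6,7-tris(TBSO)-8-[4-(TBSO)-5-(1-hydroxy-5-phenylpent-2-yn-1-yl)-2-methoxyphenoxy]-2-(2-phenylethyl)-5,6,7,8-tetrahydro-4H-chromen-4-one (two side-chain epimers) | COc1cc(O[Si](C)(C)C(C)(C)C)c(C(O)C#CCCc2ccccc2)cc1O[C@@H]1c2oc(CCc3ccccc3)cc(=O)c2[C@H](O[Si](C)(C)C(C)(C)C)[C@@H](O[Si](C)(C)C(C)(C)C)[C@@H]1O[Si](C)(C)C(C)(C)C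
F12 | step 18 | (5S,6R,7R,8S)-5,6,7-tris(TBSO)-8-[4-(TBSO)-2-methoxy-5-(5-phenylpent-2-ynoyl)phenoxy]-2-(2-phenylethyl)-5,6,7,8-tetrahydro-4H-chromen-4-one | COc1cc(O[Si](C)(C)C(C)(C)C)c(C(=O)C#CCCc2ccccc2)cc1O[C@@H]1c2oc(CCc3ccccc3)cc(=O)c2[C@H](O[Si](C)(C)C(C)(C)C)[C@@H](O[Si](C)(C)C(C)(C)C)[C@@H]1O[Si](C)(C)C(C)(C)C
A1 | alternative 1 | 6-O-TBS 7,8-O-isopropylidene derivative of (6,7,8)-trihydroxy-2-(2-phenylethyl)-7,8-dihydro-4H-chromene-4,5(6H)-dione (O6 trans to O7, O7 cis to O8) | CC1(C)O[C@@H]2c3oc(CCc4ccccc4)cc(=O)c3C(=O)[C@@H](O[Si](C)(C)C(C)(C)C)[C@@H]2O1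
A2 | alternative 1 | 6-(TBSO)-4,5-(isopropylidenedioxy)-3-(pyrrolidin-1-yl)cyclohex-2-en-1-one (acetonide cis, silyloxy group trans to it) | CC1(C)O[C@@H]2C(N3CCCC3)=CC(=O)[C@@H](O[Si](C)(C)C(C)(C)C)[C@@H]2O1
A3 | alternative 1 | 6-hydroxy-7-methoxy-2-(2-phenylethyl)-4H-chromen-4-one | COc1cc2oc(CCc3ccccc3)cc(=O)c2cc1O
A4 | alternative 2 | 5,6,7-tri-O-benzyl ether of 34 | COc1cc2oc(CCc3ccccc3)cc(=O)c2cc1O[C@@H]1c2oc(CCc3ccccc3)cc(=O)c2[C@H](OCc2ccccc2)[C@@H](OCc2ccccc2)[C@@H]1OCc1ccccc1
A5 | alternative 2 | 1-{5-[(2-acetyl-4,5,6-tris(benzyloxy)-1-hydroxycyclohex-1-en-3... -yl)oxy]-2-hydroxy-4-methoxyphenyl}ethanone, i.e. the bis(acetyl) ether with the ring configuration of 34 | COc1cc(O)c(C(C)=O)cc1O[C@@H]1C(O)=C(C(C)=O)[C@H](OCc2ccccc2)[C@@H](OCc2ccccc2)[C@@H]1OCc1ccccc1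
A6 | alternative 2 | methyl 3-phenylpropanoate | COC(=O)CCc1ccccc1
A7 | alternative 3 | isoxazole-fused tri-O-benzyl cyclitol aryl ether with a 2-(TBSO)-4-phenylbutyl side chain | COc1cc2oc(CCc3ccccc3)cc(=O)c2cc1O[C@@H]1c2noc(CC(O[Si](C)(C)C(C)(C)C)CCc3ccccc3)c2[C@H](OCc2ccccc2)[C@@H](OCc2ccccc2)[C@@H]1OCc1ccccc1
A8 | alternative 3 | open-chain aldoxime: 2-aryloxy-3,4,5-tris(benzyloxy)-9-(TBSO)-11-phenylundec-6-ynal oxime with the configuration of A7 | COc1cc2oc(CCc3ccccc3)cc(=O)c2cc1O[C@H](C=NO)[C@@H](OCc1ccccc1)[C@H](OCc1ccccc1)[C@@H](OCc1ccccc1)C#CCC(O[Si](C)(C)C(C)(C)C)CCc1ccccc1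
A9 | alternative 3 | D-glucose (pyranose form) | OC[C@H]1OC(O)[C@H](O)[C@@H](O)[C@@H]1O
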